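**Retrosynthetic overview**

1. Target ⇐ acetylation and alkynol cycloisomerisation (dihydrofuran, last ring) ⇐ spiro-tetrahydrofuran by stereospecific 5-exo opening of a Sharpless-derived C13 epoxide by the 9α-OH ⇐ C11–C12 bond by opening a 9α,11-epoxide with the dianion of methallyl alcohol.
2. 9α,11-Epoxide ⇐ C9 ketone / 6β-ol ⇐ bicyclic aldehyde 15. Its formyl group on C6 (excised to the C6 ketone, then reduced) and its methylsulfanyl group on C9 (hydrolysed to the C9 ketone) are the removable activators of the key step.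
3. Key disconnection: rings A and B are formed together by an enantioselective intramolecular Diels–Alder reaction of the acyclic trienal 14, which makes C5–C10 and C6–C7.
4. Enabling feature: ring B (C5–C6–C7–C8–C9–C10) carries its two heteroatom-bearing carbons, C6 (acetoxy) and C9 (ether oxygen), in a 1,4 relation and shares the C5–C10 bond with ring A. This maps onto a donor diene C7=C8–C9(X)=C10 and an acceptor dienophile C5=C6 of matched polarity, with C1–C4 of ring A as the tether.
5. Ring order: A and B (step 6), temporary oxiranes (steps 11 and 13), tetrahydrofuran (step 16), dihydrofuran (step 17). The diene geometry comes from syn-carbocupration of an alkynyl sulfide.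

Key step: step 6

Assumption: labdane numbering (C1–C20) and α/β descriptors (C10 methyl = β) are used for all decalin intermediates; the target is (5S,6R,8R,9R,10S,13R). Commercial solutions of LiN(iPr)2, n-BuLi, MeMgBr and iBu2AlH are used as such.

**Route**

Step 1
Reactants: 1 5-chloropent-1-yne
Product: 3 5-chloro-1-(methylsulfanyl)pent-1-yne, via lithium alkynide 2 (not isolated)
Conditions: n-BuLi, THF, −78 °C; MeSSMe, −78 → 0 °C
Reagents that add atoms: dimethyl disulfide (CSSC)
Why: Deprotonation of the terminal alkyne and sulfenylation of the acetylide by the disulfide is the standard synthesis of 1-alkynyl sulfides and creates no stereocentre.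

Step 2
Reactants: 4 2-methylpropanenitrile; 3 5-chloro-1-(methylsulfanyl)pent-1-yne
Product: 6 2,2-dimethyl-7-(methylsulfanyl)hept-6-ynenitrile, via lithiated nitrile 5 (not isolated)
Conditions: LiN(iPr)2, THF, −78 °C; then 3, NaI (10 mol %), DMPU, −78 → 23 °C
Reagents that add atoms: none
Why: SN2 alkylation of the tertiary nitrile-stabilised carbanion by the primary chloride (iodide exchange in situ) builds the C4 quaternary carbon with its two methyl groups.

Step 3
Reactants: 6 2,2-dimethyl-7-(methylsulfanyl)hept-6-ynenitrile; 7 2-bromoprop-1-ene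
Product: 10 (6Z)-2,2,6,8-tetramethyl-7-(methylsulfanyl)nona-6,8-dienenitrile, via alkenylcopper 8 (not isolated), via alkenylzinc bromide 9 (not isolated)
Conditions: MeMgBr, CuBr·SMe2, THF, −40 → −10 °C; then ZnBr2, Pd(PPh3)4 (5 mol %), 7, 0 → 23 °C
Reagents that add atoms: methylmagnesium bromide (C[Mg]Br)
Why: syn-Carbocupration of a 1-alkynyl sulfide puts copper on the sulfur-bearing carbon and methyl on the distal carbon, and transmetalation to zinc followed by Negishi vinylation proceeds with retention, so methyl and isopropenyl end up cis and the tether cis to sulfur (6Z).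

Step 4
Reactants: 10 (6Z)-2,2,6,8-tetramethyl-7-(methylsulfanyl)nona-6,8-dienenitrile
Product: 12 (6Z)-2,2,6,8-tetramethyl-7-(methylsulfanyl)nona-6,8-dienal, via aluminium aldimine 11 (not isolated)
Conditions: iBu2AlH, PhMe, −78 °C; then 1 M HCl, 0 °C
Reagents that add atoms: water (O)
Why: Partial reduction of the hindered tertiary nitrile stops at the N-aluminio aldimine, which is hydrolysed on work-up while the acid-tolerant vinyl sulfide survives.

Step 5
Reactants: 12 (6Z)-2,2,6,8-tetramethyl-7-(methylsulfanyl)nona-6,8-dienal; 13 2-(triphenylphosphoranylidene)acetaldehyde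
Product: 14 (2E,8Z)-4,4,8,10-tetramethyl-9-(methylsulfanyl)undeca-2,8,10-trienal
Conditions: PhMe, 70 °C
Reagents that add atoms: none
Why: Wittig olefination with the stabilised formyl ylide gives the (E)-enal, which supplies C6 and the temporary formyl activator.

Step 6
Reactants: 14 (2E,8Z)-4,4,8,10-tetramethyl-9-(methylsulfanyl)undeca-2,8,10-trienal
Product: 15 (1S,4aS,8aS)-3,4a,8,8-tetramethyl-4-(methylsulfanyl)-1,2,4a,5,6,7,8,8a-octahydronaphthalene-1-carbaldehyde (trans-fused; formyl on C6 α)
Conditions: (2S,5S)-5-benzyl-2-tert-butyl-3-methylimidazolidin-4-one·CF3CO2H (20 mol %), MeCN/H2O (98:2), −10 → 4 °C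
Reagents that add atoms: none
Why: Condensation of the enal with the imidazolidinone gives an (E)-iminium ion whose electrophilic C5 is attacked by C10, the nucleophilic terminus of the 2-(methylsulfanyl)diene, in a concerted but strongly asynchronous type 1 intramolecular Diels–Alder reaction (in the limit a Michael addition followed by enamine-to-thionium ring closure); hydrolysis then releases 15 and the catalyst. The closest known reaction is the imidazolidinone-catalysed intramolecular Diels–Alder reaction of (E)-deca-2,7,9-trienals to trans-decalins, here applied to a sulfur-activated tetrasubstituted diene. Ring A closes through the C5–C10 bond with the four-carbon tether in a chair (6-exo with respect to the iminium acceptor), and ring B closes through the C6–C7 bond as the new cyclohexene (6-endo in the stepwise description). C5 is set by the catalyst, whose benzyl group shields one face of the iminium so that C10 adds to the open face (5S); C10 is set relative to C5 by the endo transition state with the tether on the outer position of the (8Z)-vinyl sulfide, which gives the trans ring fusion with the C10 methyl anti to H5 (10S); the C6 configuration follows from the (E)-enal and is erased later. The step needs endo (trans) and facial selectivity, secured by iminium activation and the defined diene geometry; regiochemistry is fixed by the tether, with which the sulfur donor at C9 is polarity-matched, and the gem-dimethyl group at C4 favours the folded reactive conformer.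

Step 7
Reactants: 15 (1S,4aS,8aS)-3,4a,8,8-tetramethyl-4-(methylsulfanyl)-1,2,4a,5,6,7,8,8a-octahydronaphthalene-1-carbaldehyde
Product: 17 (4aS,8aS)-3,4a,8,8-tetramethyl-4-(methylsulfanyl)-4a,5,6,7,8,8a-hexahydronaphthalen-1(2H)-one, via enamine 16 (not isolated)
Conditions: piperidine, 4 Å MS, PhMe, 23 °C; then CuCl (10 mol %), O2 (1 atm), MeCN, 0 → 23 °C
Reagents that add atoms: dioxygen (O=O)
Why: Copper-catalysed aerobic cleavage of the enamine C=C (oxidative deformylation of an α-branched aldehyde) removes the activating carbon and leaves the C6 ketone, with the less electron-rich vinyl sulfide untouched and C5 held trans as the stable ring fusion.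

Step 8
Reactants: 17 (4aS,8aS)-3,4a,8,8-tetramethyl-4-(methylsulfanyl)-4a,5,6,7,8,8a-hexahydronaphthalen-1(2H)-one
Product: 18 (1R,4aS,8aS)-3,4a,8,8-tetramethyl-4-(methylsulfanyl)-1,2,4a,5,6,7,8,8a-octahydronaphthalen-1-ol (6β-OH)
Conditions: NaBH4, MeOH/CH2Cl2, −20 → 0 °C
Reagents that add atoms: none
Why: Substrate-controlled hydride reduction, in which the β face of C6 is blocked by the syn-axial methyl groups on C10 and C4, so hydride enters from the α face and gives the axial 6β-alcohol (6R).

Step 9
Reactants: 18 (1R,4aS,8aS)-3,4a,8,8-tetramethyl-4-(methylsulfanyl)-1,2,4a,5,6,7,8,8a-octahydronaphthalen-1-ol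
Product: 19 (2R,4R,4aS,8aS)-4-hydroxy-2,5,5,8a-tetramethyloctahydronaphthalen-1(2H)-one (C9 ketone, 8α-methyl, 6β-OH)
Conditions: HgCl2, CaCO3, MeCN/H2O (4:1), 50 °C; then NaOMe (cat.), MeOH, 23 °C
Reagents that add atoms: water (O)
Why: Thiophile-assisted hydrolysis of the vinyl sulfide unveils the C9 ketone, and base equilibration through the enolate places the C8 methyl equatorial (8R), which avoids the 1,3-diaxial clash with the C10 methyl.

Step 10
Reactants: 19 (2R,4R,4aS,8aS)-4-hydroxy-2,5,5,8a-tetramethyloctahydronaphthalen-1(2H)-one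
Product: 20 (1R,3R,4aS,8aS)-3,4a,8,8-tetramethyl-4-methylidenedecahydronaphthalen-1-ol
Conditions: Ph3PCH3Br, KOtBu (excess), PhMe, 90 °C
Reagents that add atoms: methyltriphenylphosphonium bromide (C[P+](c1ccccc1)(c1ccccc1)c1ccccc1.[Br-])
Why: Wittig methylenation under forcing conditions suited to hindered ketones introduces C11, and C8 stays in its thermodynamic configuration.

Step 11
Reactants: 20 (1R,3R,4aS,8aS)-3,4a,8,8-tetramethyl-4-methylidenedecahydronaphthalen-1-ol
Product: 21 9α,11-epoxide of 20 (spiro-oxirane at C9 with the oxygen on the α face, 6β-OH retained)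
Conditions: mCPBA, NaHCO3, CH2Cl2, 0 °C
Reagents that add atoms: 3-chloroperoxybenzoic acid (OOC(=O)c1cccc(Cl)c1)
Why: Prilezhaev epoxidation of the exocyclic alkene from the α face, opposite the axial C10 methyl that covers the β face, sets the C9–O bond α.

Step 12
Reactants: 21 9α,11-epoxide of 20; 22 2-methylprop-2-en-1-ol
Product: 24 (1R,2R,4R,4aS,8aS)-1-[3-(hydroxymethyl)but-3-en-1-yl]-2,5,5,8a-tetramethyldecahydronaphthalene-1,4-diol, via dianion 23 (not isolated)
Conditions: 22, n-BuLi (2 equiv per 22), TMEDA, Et2O, 0 → 23 °C; then 21, THF, 0 → 40 °C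
Reagents that add atoms: none
Why: The carbon-nucleophilic allyllithium dianion of methallyl alcohol opens the oxirane by SN2 at its primary carbon, which forms C11–C12 and leaves the 9α tertiary alcohol without touching C9.

Step 13
Reactants: 24 (1R,2R,4R,4aS,8aS)-1-[3-(hydroxymethyl)but-3-en-1-yl]-2,5,5,8a-tetramethyldecahydronaphthalene-1,4-diol
Product: 25 (1R,2R,4R,4aS,8aS)-1-{2-[(2S)-2-(hydroxymethyl)oxiran-2-yl]ethyl}-2,5,5,8a-tetramethyldecahydronaphthalene-1,4-diol
Conditions: Ti(OiPr)4, L-(+)-diethyl tartrate, t-BuOOH, 4 Å MS, CH2Cl2, −20 °C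
Reagents that add atoms: tert-butyl hydroperoxide (CC(C)(C)OO)
Why: Sharpless asymmetric epoxidation of the 2-substituted allylic alcohol is reagent-controlled, and L-(+)-tartrate should give the (S)-oxirane at C13, as it gives (S)-2-methylglycidol from methallyl alcohol.

Step 14
Reactants: 25 (1R,2R,4R,4aS,8aS)-1-{2-[(2S)-2-(hydroxymethyl)oxiran-2-yl]ethyl}-2,5,5,8a-tetramethyldecahydronaphthalene-1,4-diol
Product: 26 (2R)-2-{2-[(1R,2R,4R,4aS,8aS)-1,4-dihydroxy-2,5,5,8a-tetramethyldecahydronaphthalen-1-yl]ethyl}oxirane-2-carbaldehyde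
Conditions: TEMPO (10 mol %), PhI(OAc)2, NaHCO3, CH2Cl2, 0 °C
Reagents that add atoms: none
Why: Oxoammonium (TEMPO) oxidation is selective for the primary alcohol over the hindered axial 6β-OH and the tertiary 9α-OH, and the buffer keeps the epoxide closed.

Step 15
Reactants: 26 (2R)-2-{2-[(1R,2R,4R,4aS,8aS)-1,4-dihydroxy-2,5,5,8a-tetramethyldecahydronaphthalen-1-yl]ethyl}oxirane-2-carbaldehyde
Product: 27 (1R,2R,4R,4aS,8aS)-1-{2-[(2S)-2-ethynyloxiran-2-yl]ethyl}-2,5,5,8a-tetramethyldecahydronaphthalene-1,4-diol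
Conditions: dimethyl (1-diazo-2-oxopropyl)phosphonate, K2CO3, MeOH, 0 → 23 °C
Reagents that add atoms: dimethyl (1-diazo-2-oxopropyl)phosphonate (CC(=O)C(=[N+]=[N-])P(=O)(OC)OC)
Why: Seyferth–Gilbert homologation with the Ohira–Bestmann reagent turns the aldehyde into the terminal alkyne (C14≡C15) under mild base, and the quaternary C13 cannot epimerise.

Step 16
Reactants: 27 (1R,2R,4R,4aS,8aS)-1-{2-[(2S)-2-ethynyloxiran-2-yl]ethyl}-2,5,5,8a-tetramethyldecahydronaphthalene-1,4-diol
Product: 28 (5S,6R,8R,9R,10S,13R)-9,13-epoxylabd-14-yne-6,16-diol (spiro-tetrahydrofuran; C13 carries ethynyl and hydroxymethyl)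
Conditions: (+)-camphor-10-sulfonic acid (10 mol %), CH2Cl2, −20 → 0 °C
Reagents that add atoms: none
Why: Acid-catalysed intramolecular 5-exo-tet opening of the epoxide at its tertiary propargylic carbon by the 9α-OH proceeds with inversion, which closes the tetrahydrofuran ring, sets C13 as R and frees the C16 hydroxyl.

Step 17
Reactants: 28 (5S,6R,8R,9R,10S,13R)-9,13-epoxylabd-14-yne-6,16-diol
Product: 29 (5S,6R,8R,9R,10S,13R)-9,13:15,16-diepoxylabd-14-en-6-ol
Conditions: Mo(CO)6 (20 mol %), Et3N, Et2O, hν (350 nm), 23 °C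
Reagents that add atoms: none
Why: Metal-vinylidene endo-cycloisomerisation of the homopropargylic alcohol gives the 2,3-dihydrofuran under basic conditions that spare the acid-labile allylic spiro-ether and leave all stereocentres untouched.

Step 18
Reactants: 29 (5S,6R,8R,9R,10S,13R)-9,13:15,16-diepoxylabd-14-en-6-ol
Product: 30 (5S,6R,8R,9R,10S,13R)-9,13:15,16-diepoxylabd-14-en-6-yl acetate (target)
Conditions: Ac2O, DMAP, Et3N, CH2Cl2, 23 → 40 °C
Reagents that add atoms: acetic anhydride (CC(=O)OC(C)=O)
Why: DMAP-catalysed acylation of the only free hydroxyl (axial 6β-OH) under non-acidic conditions completes the target with retention at C6.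

**Compound list**

1 | 5-chloropent-1-yne | ClCCCC#C | starting material
2 | lithium 5-chloropent-1-yn-1-ide | ClCCCC#C[Li] | intermediate (not isolated)
3 | 5-chloro-1-(methylsulfanyl)pent-1-yne | ClCCCC#CSC | intermediate
4 | 2-methylpropanenitrile | CC(C)C#N | starting material
5 | 2-lithio-2-methylpropanenitrile | CC(C)([Li])C#N | intermediate (not isolated)
6 | 2,2-dimethyl-7-(methylsulfanyl)hept-6-ynenitrile | N#CC(C)(C)CCCC#CSC | intermediate
7 | 2-bromoprop-1-ene | CC(Br)=C | starting material
8 | alkenylcopper from syn-methylcupration of 6 | N#CC(C)(C)CCC/C(C)=C(SC)/[Cu] | intermediate (not isolated)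
9 | alkenylzinc bromide from 8 | N#CC(C)(C)CCC/C(C)=C(SC)/[Zn]Br | intermediate (not isolated)
10 | (6Z)-2,2,6,8-tetramethyl-7-(methylsulfanyl)nona-6,8-dienenitrile | N#CC(C)(C)CCC/C(C)=C(SC)/C(C)=C | intermediate
11 | N-(diisobutylaluminio) aldimine of 12 | CC(C)C[Al](CC(C)C)N=CC(C)(C)CCC/C(C)=C(SC)/C(C)=C | intermediate (not isolated)
12 | (6Z)-2,2,6,8-tetramethyl-7-(methylsulfanyl)nona-6,8-dienal | O=CC(C)(C)CCC/C(C)=C(SC)/C(C)=C | intermediate
13 | 2-(triphenylphosphoranylidene)acetaldehyde | O=CC=P(c1ccccc1)(c1ccccc1)c1ccccc1 | starting material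
14 | (2E,8Z)-4,4,8,10-tetramethyl-9-(methylsulfanyl)undeca-2,8,10-trienal | O=C/C=C/C(C)(C)CCC/C(C)=C(SC)/C(C)=C | intermediate
15 | (1S,4aS,8aS)-3,4a,8,8-tetramethyl-4-(methylsulfanyl)-1,2,4a,5,6,7,8,8a-octahydronaphthalene-1-carbaldehyde | O=C[C@H]1CC(C)=C(SC)[C@@]2(C)CCCC(C)(C)[C@H]12 | intermediate
16 | piperidine enamine of 15 | C(=C1CC(C)=C(SC)[C@@]2(C)CCCC(C)(C)[C@H]12)N1CCCCC1 | intermediate (not isolated)
17 | (4aS,8aS)-3,4a,8,8-tetramethyl-4-(methylsulfanyl)-4a,5,6,7,8,8a-hexahydronaphthalen-1(2H)-one | O=C1CC(C)=C(SC)[C@@]2(C)CCCC(C)(C)[C@H]12 | intermediate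
18 | (1R,4aS,8aS)-3,4a,8,8-tetramethyl-4-(methylsulfanyl)-1,2,4a,5,6,7,8,8a-octahydronaphthalen-1-ol | O[C@@H]1CC(C)=C(SC)[C@@]2(C)CCCC(C)(C)[C@H]12 | intermediate
19 | (2R,4R,4aS,8aS)-4-hydroxy-2,5,5,8a-tetramethyloctahydronaphthalen-1(2H)-one | O[C@@H]1C[C@@H](C)C(=O)[C@@]2(C)CCCC(C)(C)[C@H]12 | intermediate
20 | (1R,3R,4aS,8aS)-3,4a,8,8-tetramethyl-4-methylidenedecahydronaphthalen-1-ol | O[C@@H]1C[C@@H](C)C(=C)[C@@]2(C)CCCC(C)(C)[C@H]12 | intermediate
21 | 9α,11-epoxide of 20 (spiro-oxirane, oxygen α, 6β-OH) | O[C@@H]1C[C@@H](C)[C@]3(CO3)[C@@]2(C)CCCC(C)(C)[C@H]12 | intermediate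
22 | 2-methylprop-2-en-1-ol | CC(=C)CO | starting material
23 | dilithium dianion of 22 (C,O-dilithiated) | [Li]CC(=C)CO[Li] | intermediate (not isolated)
24 | (1R,2R,4R,4aS,8aS)-1-[3-(hydroxymethyl)but-3-en-1-yl]-2,5,5,8a-tetramethyldecahydronaphthalene-1,4-diol | O[C@@H]1C[C@@H](C)[C@](O)(CCC(=C)CO)[C@@]2(C)CCCC(C)(C)[C@H]12 | intermediate
25 | (1R,2R,4R,4aS,8aS)-1-{2-[(2S)-2-(hydroxymethyl)oxiran-2-yl]ethyl}-2,5,5,8a-tetramethyldecahydronaphthalene-1,4-diol | O[C@@H]1C[C@@H](C)[C@](O)(CC[C@@]3(CO3)CO)[C@@]2(C)CCCC(C)(C)[C@H]12 | intermediate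
26 | (2R)-2-{2-[(1R,2R,4R,4aS,8aS)-1,4-dihydroxy-2,5,5,8a-tetramethyldecahydronaphthalen-1-yl]ethyl}oxirane-2-carbaldehyde | O[C@@H]1C[C@@H](C)[C@](O)(CC[C@@]3(CO3)C=O)[C@@]2(C)CCCC(C)(C)[C@H]12 | intermediate
27 | (1R,2R,4R,4aS,8aS)-1-{2-[(2S)-2-ethynyloxiran-2-yl]ethyl}-2,5,5,8a-tetramethyldecahydronaphthalene-1,4-diol | O[C@@H]1C[C@@H](C)[C@](O)(CC[C@@]3(CO3)C#C)[C@@]2(C)CCCC(C)(C)[C@H]12 | intermediate
28 | (5S,6R,8R,9R,10S,13R)-9,13-epoxylabd-14-yne-6,16-diol | O[C@@H]1C[C@@H](C)[C@]2(CC[C@](CO)(C#C)O2)[C@@]2(C)CCCC(C)(C)[C@H]12 | intermediate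
29 | (5S,6R,8R,9R,10S,13R)-9,13:15,16-diepoxylabd-14-en-6-ol | O[C@@H]1C[C@@H](C)[C@]2(CC[C@]3(C=COC3)O2)[C@@]2(C)CCCC(C)(C)[C@H]12 | intermediate
30 | (5S,6R,8R,9R,10S,13R)-9,13:15,16-diepoxylabd-14-en-6-yl acetate | CC(=O)O[C@@H]1C[C@@H](C)[C@]2(CC[C@]3(C=COC3)O2)[C@@]2(C)CCCC(C)(C)[C@H]12 | target

**Totals and risks**

Total step count: 18. Longest linear sequence: 18 steps (fully linear from 1).

Steps most likely to fail:

Step 6. The C5–C10 bond joins a carbon that becomes quaternary to a neopentyl-type methine, so the iminium may react too slowly with the tetrasubstituted diene terminus. Alternatively, facial or endo control may erode; a cis-fused adduct would have to be removed before step 7, because equilibration at C5 would carry it into the enantiomeric series. The fallback is auxiliary-controlled and Lewis-acid-promoted and sets out from 12. Horner–Wadsworth–Emmons reaction with diethyl {2-[(4S)-4-benzyl-2-oxo-1,3-oxazolidin-3-yl]-2-oxoethyl}phosphonate (LiCl, iPr2NEt, MeCN) should give the (E)-trienimide F1. Me2AlCl (CH2Cl2, −30 °C) should then promote the chelation-controlled endo cycloaddition, in which the diene adds anti to the benzyl group of the s-cis enoyl chelate, to give the trans-fused imide F2 with the same 5S,10S sense. LiBH4 should release the auxiliary and give the primary alcohol F3, and SO3·pyridine/DMSO/Et3N oxidation should return the route at 15.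

Step 12. SN2 attack at the oxirane CH2, which sits between the C10 quaternary centre and the C8 methyl, may be slow, and the basic dianion may instead isomerise the epoxide to an allylic alcohol. The fallback replaces the polar C–C bond formation by a radical one and sets out from 21. LiI/AcOH in THF should open the oxirane at the primary carbon to give the iodohydrin F4. Keck radical allylation of F4 with 2-[(tributylstannyl)methyl]prop-2-en-1-ol (AIBN, PhH, 80 °C), which is insensitive to the neopentyl environment, should give triol 24, where the route is rejoined.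

Step 16. Partial ionisation of the tertiary propargylic epoxide before ring closure would leak stereochemical information at C13. In addition, premature cyclisation at the epoxy alcohol stage (steps 13 and 14) would make the two one-carbon arms on C13 identical. The fallback closes the ring on a non-propargylic epoxide with the arms already differentiated and sets out from 24. Sharpless epoxidation with D-(−)-diethyl tartrate should give the C13-epimeric epoxy alcohol F5, and TBSCl/imidazole should give its primary silyl ether F6. Acid-catalysed 5-exo opening with inversion should give the spiro-tetrahydrofuran F7, in which the silyloxymethyl arm is C16 and the newly freed hydroxymethyl arm is C14. TEMPO/PhI(OAc)2 oxidation should give the aldehyde F8 and Ohira–Bestmann homologation the alkyne F9. Bu4NF should then return the route at 28.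

Further compounds
F1 | step 6 | (4S)-4-benzyl-3-[(2E,8Z)-4,4,8,10-tetramethyl-9-(methylsulfanyl)undeca-2,8,10-trienoyl]-1,3-oxazolidin-2-one | O=C(/C=C/C(C)(C)CCC/C(C)=C(SC)/C(C)=C)N1[C@@H](Cc2ccccc2)COC1=O
F2 | step 6 | (4S)-4-benzyl-3-{[(1S,4aS,8aS)-3,4a,8,8-tetramethyl-4-(methylsulfanyl)-1,2,4a,5,6,7,8,8a-octahydronaphthalen-1-yl]carbonyl}-1,3-oxazolidin-2-one | O=C([C@H]1CC(C)=C(SC)[C@@]2(C)CCCC(C)(C)[C@H]12)N1[C@@H](Cc2ccccc2)COC1=O
F3 | step 6 | [(1S,4aS,8aS)-3,4a,8,8-tetramethyl-4-(methylsulfanyl)-1,2,4a,5,6,7,8,8a-octahydronaphthalen-1-yl]methanol | OC[C@H]1CC(C)=C(SC)[C@@]2(C)CCCC(C)(C)[C@H]12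
F4 | step 12 | (1R,2R,4R,4aS,8aS)-1-(iodomethyl)-2,5,5,8a-tetramethyldecahydronaphthalene-1,4-diol | O[C@@H]1C[C@@H](C)[C@](O)(CI)[C@@]2(C)CCCC(C)(C)[C@H]12
F5 | step 16 | C13 epimer of 25 (oxirane from D-(−)-diethyl tartrate) | O[C@@H]1C[C@@H](C)[C@](O)(CC[C@]3(CO3)CO)[C@@]2(C)CCCC(C)(C)[C@H]12
F6 | step 16 | primary tert-butyldimethylsilyl ether of F5 | O[C@@H]1C[C@@H](C)[C@](O)(CC[C@]3(CO3)CO[Si](C)(C)C(C)(C)C)[C@@]2(C)CCCC(C)(C)[C@H]12
F7 | step 16 | 9,13-epoxide with C13 bearing silyloxymethyl (C16) and hydroxymethyl (C14), 6β-OH | O[C@@H]1C[C@@H](C)[C@]2(CC[C@](CO[Si](C)(C)C(C)(C)C)(CO)O2)[C@@]2(C)CCCC(C)(C)[C@H]12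
F8 | step 16 | C14 aldehyde from F7 | O[C@@H]1C[C@@H](C)[C@]2(CC[C@](CO[Si](C)(C)C(C)(C)C)(C=O)O2)[C@@]2(C)CCCC(C)(C)[C@H]12
F9 | step 16 | 16-O-tert-butyldimethylsilyl ether of 28 | O[C@@H]1C[C@@H](C)[C@]2(CC[C@](CO[Si](C)(C)C(C)(C)C)(C#C)O2)[C@@]2(C)CCCC(C)(C)[C@H]12
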